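Ericifolione is numbered as a chromene: pyran ring O1, C2, C3, C4, C4a, C8a fused to ring A, enol ring B on C2. The route rests on cutting O1–C2 and rejoining C2 to C4a: the pyran is the two-atom ring expansion of a spiro cyclobutane (C4a, C4, C3, C2) in which the C2 oxygen and the ring A β-triketone at C4a stand in a de Mayo (donor–acceptor) relationship. In one operation fluoride triggers retro-aldol opening to the six-membered lactol, expels a traceless carbinol tether carbon as acetaldehyde and unites C2 with syncarpic acid. The precursor is a silicon-tethered [2+2] photoadduct whose carbinol centre, set by catalytic asymmetric methylation, controls C4.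

Key step: step 5

Assumption: syncarpic acid (3) and (E)-2-isopropyl-5-methylhex-2-enal (1, the self-condensation product of isovaleraldehyde) are taken as commercial; any Z isomer of 1 is removed at the stage of 2.

Step 1
Reactants: 1 (E)-2-isopropyl-5-methylhex-2-enal
Product: 2 (2S,3E)-3-isopropyl-6-methylhept-3-en-2-ol
Conditions: Me2Zn, (−)-3-exo-morpholinoisoborneol (5 mol %), toluene/hexane, 0 °C; then 1 M HCl
Reagents that add atoms: dimethylzinc C[Zn]C
Why: Amino-alcohol-catalysed enantioselective 1,2-addition of a dialkylzinc to an aldehyde, in which the zinc aminoalkoxide should deliver methyl to the Si face of the α-branched enal and so set the (S)-carbinol centre, leaving the trisubstituted alkene untouched.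

Step 2
Reactants: 3 syncarpic acid
Product: 5 2-(hydroxymethylene)syncarpic acid, via enaminone 4 (not isolated)
Conditions: Me2NCH(OMe)2, CH2Cl2, rt; then 2 M HCl, THF, rt
Reagents that add atoms: N,N-dimethylformamide dimethyl acetal COC(OC)N(C)C; water O
Why: Condensation of the acidic 1,3-dione carbon with the amide acetal followed by enaminone hydrolysis should give the enolised formyl triketone, with no stereocentre formed and no E/Z isomers because ring A is symmetric.

Step 3
Reactants: 2 (2S,3E)-3-isopropyl-6-methylhept-3-en-2-ol; 5 2-(hydroxymethylene)syncarpic acid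
Product: 7 mixed silyl ketal (silicon-tethered diene), via silyl triflate 6 (not isolated)
Conditions: tBu2Si(OTf)2, 2,6-lutidine, CH2Cl2, −78 → 0 °C (with 2); then 5, Et3N, 0 °C → rt
Reagents that add atoms: di-tert-butylsilyl bis(trifluoromethanesulfonate) CC(C)(C)[Si](OS(=O)(=O)C(F)(F)F)(OS(=O)(=O)C(F)(F)F)C(C)(C)C
Why: Stepwise O-silylation (temporary silicon tether, unsymmetrical silyl ketal formation) in which the hindered bis-triflate should take up the secondary alcohol once and the remaining silyl triflate is then captured by the unhindered exocyclic oxygen of the vinylogous acid 5, the carbinol centre being unaffected.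

Step 4
Reactants: 7 mixed silyl ketal (silicon-tethered diene)
Product: 8 spirocyclobutane photoadduct
Conditions: hν (λ > 300 nm, Pyrex), degassed MeCN (0.005 M), 0 °C
Reagents that add atoms: none
Why: Intramolecular enone–alkene [2+2] photocycloaddition through a temporary silicon tether (de Mayo-type photoadduct of a formyl-β-dicarbonyl enol derivative), in which the excited β-silyloxy enedione should bond first from C2 to C3 to close the six-membered 1,3-dioxa-2-silinane (straight mode, cis ring fusion) and the 1,4-biradical then closes C4a–C4, the (S)-carbinol centre fixing the alkene face (tether methyl equatorial, carbinol hydrogen turned towards the isopropyl group in the chair-like closure) and hence C3, and retention of the E geometry (isobutyl cis to isopropyl, exo to the silinane) fixing C4, with minor diastereomers removed by chromatography.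

Step 5
Reactants: 8 spirocyclobutane photoadduct; 3 syncarpic acid
Product: 12 ericifolione, via cyclobutanediol 9 (not isolated), via hydroxy aldehyde 10 (not isolated), via lactol 11 (not isolated)
Conditions: Bu4NF, THF, 0 °C → rt; then TsOH·H2O, 3, 40 °C
Reagents that add atoms: none
Why: Fluoride removes the silylene, and the C2 alkoxide, which sits 1,3 to the two ring A ketones on the strained four-membered ring, undergoes retro-aldol cleavage of C2–C4a (de Mayo fragmentation) to the ring A enolate and the C2 aldehyde, after which the second alkoxide, now β to that aldehyde at the quaternary C3, undergoes a second retro-aldol that expels the tether carbon as acetaldehyde. On acidification the ring A enol oxygen closes onto the aldehyde to give lactol 11 (6-exo-trig), so the four cyclobutane carbons C4a, C4, C3, C2 reappear in the pyran with C8a and O1 inserted into the broken bond; the closest known chemistry is the de Mayo photocycloaddition/retro-aldol route to dihydropyran lactols, followed by acid-catalysed Knoevenagel condensation/oxa-Michael addition of a cyclic 1,3-dione. Syncarpic acid then attacks C2 through the cyclic oxocarbenium ion or, after ring opening, through the alkylidene of ring B, which recloses by 6-exo-trig oxa-Michael addition. C4 is carried over unchanged from 8, C3 is set by protonation of the aldehyde enolate and acid equilibration trans to the C4 isobutyl group (both pseudoaxial, away from the C5 carbonyl), and C2 is set under thermodynamic control by the reversible oxa-Michael step, ring B taking the equatorial position cis to the C3 isopropyl group. The step needs cleavage of C2–C4a and of no other cyclobutane bond, which the diketone acceptor at C4a secures, and it needs C4 to stay fixed, which is secured because ring A is an enolate (not a leaving group) during the basic phase and the union is run under acid and not amine catalysis.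

Compound list (atom labels of the target are used for 8–11)
1 | (E)-2-isopropyl-5-methylhex-2-enal | CC(C)C/C=C(\C(C)C)C=O | starting material
2 | (2S,3E)-3-isopropyl-6-methylhept-3-en-2-ol | C[C@H](O)/C(C(C)C)=C/CC(C)C | intermediate
3 | syncarpic acid (2,2,4,4-tetramethylcyclohexane-1,3,5-trione) | CC1(C)C(=O)CC(=O)C(C)(C)C1=O | starting material
4 | 2-[(dimethylamino)methylene]-4,4,6,6-tetramethylcyclohexane-1,3,5-trione | CN(C)C=C1C(=O)C(C)(C)C(=O)C(C)(C)C1=O | intermediate
5 | 2-(hydroxymethylene)-4,4,6,6-tetramethylcyclohexane-1,3,5-trione (formylsyncarpic acid, enol form) | OC=C1C(=O)C(C)(C)C(=O)C(C)(C)C1=O | intermediate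
6 | di-tert-butyl{[(2S,3E)-3-isopropyl-6-methylhept-3-en-2-yl]oxy}silyl trifluoromethanesulfonate | C[C@H](O[Si](OS(=O)(=O)C(F)(F)F)(C(C)(C)C)C(C)(C)C)/C(C(C)C)=C/CC(C)C | intermediate
7 | di-tert-butyl{[(2S,3E)-3-isopropyl-6-methylhept-3-en-2-yl]oxy}[(3,3,5,5-tetramethyl-2,4,6-trioxocyclohexylidene)methoxy]silane | C[C@H](O[Si](OC=C1C(=O)C(C)(C)C(=O)C(C)(C)C1=O)(C(C)(C)C)C(C)(C)C)/C(C(C)C)=C/CC(C)C | intermediate
8 | spirocyclobutane photoadduct: ring A spiro at C4a; C4 bears H and isobutyl; C3 bears isopropyl and the (S)-CH(CH3)O carbon; C2 bears H and O; the two oxygens are bridged by Si(tBu)2 in a cis-fused 1,3-dioxa-2-silinane; isobutyl cis to isopropyl; carbinol methyl on the same side of the silinane as C4 | CC(C)C[C@@H]1C2(C(=O)C(C)(C)C(=O)C(C)(C)C2=O)[C@H]3O[Si](C(C)(C)C)(C(C)(C)C)O[C@@H](C)[C@@]13C(C)C | intermediate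
9 | cyclobutanediol: 8 without the silylene (free C2–OH and carbinol OH), same configuration | CC(C)C[C@@H]1C2(C(=O)C(C)(C)C(=O)C(C)(C)C2=O)[C@@H](O)[C@]1([C@H](C)O)C(C)C | intermediate
10 | ring-opened hydroxy aldehyde: 2-substituted syncarpic acid (enol form) with side chain C4H(isobutyl)–C3(isopropyl)(CHO)[(S)-CH(OH)CH3] | CC(C)C[C@H](C1=C(O)C(C)(C)C(=O)C(C)(C)C1=O)[C@@](C=O)([C@H](C)O)C(C)C | intermediate
11 | (3S,4S)-2-hydroxy-4-isobutyl-3-isopropyl-6,6,8,8-tetramethyl-3,4-dihydro-2H-chromene-5,7(6H,8H)-dione (lactol, both anomers) | CC(C)C[C@@H]1C2=C(OC(O)[C@H]1C(C)C)C(C)(C)C(=O)C(C)(C)C2=O | intermediate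
12 | ericifolione, (2R,3S,4S)-2-(2-hydroxy-3,3,5,5-tetramethyl-4,6-dioxocyclohex-1-en-1-yl)-4-isobutyl-3-isopropyl-6,6,8,8-tetramethyl-3,4-dihydro-2H-chromene-5,7(6H,8H)-dione | CC(C)C[C@@H]1C2=C(O[C@@H](C3=C(O)C(C)(C)C(=O)C(C)(C)C3=O)[C@H]1C(C)C)C(C)(C)C(=O)C(C)(C)C2=O | target

Total step count: 5. Longest linear sequence: 4 steps (1 → 2 → 7 → 8 → 12, or 3 → 5 → 7 → 8 → 12).

Steps most likely to fail

Step 4. The tethered photocycloaddition may close in the crossed sense (first bond C2–C4, seven-membered ring), may discriminate the two alkene faces or the two C4 orientations poorly, or the silyl group may shift to a ring oxygen and move the chromophore into ring A. If the sense of induction proves opposite, the enantiomeric ligand in step 1 supplies the (R)-carbinol. The fallback replaces the silicon tether by a formaldehyde acetal; it sets out from 2 and 5 and comes back to the route at 10. Alcohol 2 is converted with paraformaldehyde and Me3SiCl into the chloromethyl ether F1, which alkylates the exocyclic oxygen of 5 (iPr2NEt, CH2Cl2) to give the acetal-tethered diene F2. Irradiation as in step 4 should give the dioxane-fused cyclobutane F3 through a more compact six-membered closure with no silyl shift possible. Aqueous CF3CO2H then opens the donor–acceptor cyclobutane at C2–C4a and hydrolyses the hemiformal to give 10, from which K2CO3 in MeOH releases acetaldehyde to 11 before the acid-mediated union with 3.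

Step 5. The second retro-aldol (loss of acetaldehyde) may stall, the C4 configuration may erode through reversible Michael addition while the ring is open during the union, or the kinetic C2 epimer may form. The fallback separates the union from the ring expansion and avoids ring opening; it sets out from 8 and comes back at 12. After the fluoride stage the mixture is quenched with AcOH and lactol 11 is isolated, acetylated (Ac2O, pyridine) to the anomeric acetate F4, and coupled with 3 under BF3·OEt2 in CH2Cl2 at low temperature through the cyclic oxocarbenium ion (C-glycosylation-type substitution). A final treatment with DBU equilibrates C2 if needed.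

Step 1. Methyl transfer from the less reactive dimethylzinc to the hindered α-isopropyl enal may be slow and facial control incomplete. The fallback sets the carbinol centre by reduction instead of addition; it sets out from 1 and comes back at 2. MeMgBr adds to 1 to give the racemic alcohol F5, MnO2 oxidises it to the enone F6, and CBS reduction with (R)-2-methyl-CBS-oxazaborolidine and BH3·SMe2 (large alkenyl against small methyl) should give 2.

Further compounds
F1 | step 4 | chloromethyl (2S,3E)-3-isopropyl-6-methylhept-3-en-2-yl ether | C[C@H](OCCl)/C(C(C)C)=C/CC(C)C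
F2 | step 4 | acetal-tethered diene, 2-({[(2S,3E)-3-isopropyl-6-methylhept-3-en-2-yl]oxymethoxy}methylene)-4,4,6,6-tetramethylcyclohexane-1,3,5-trione | C[C@H](OCOC=C1C(=O)C(C)(C)C(=O)C(C)(C)C1=O)/C(C(C)C)=C/CC(C)C
F3 | step 4 | 1,3-dioxane-fused spirocyclobutane (8 with CH2 in place of Si(tBu)2) | CC(C)C[C@@H]1C2(C(=O)C(C)(C)C(=O)C(C)(C)C2=O)[C@H]3OCO[C@@H](C)[C@@]13C(C)C
F4 | step 5 | anomeric acetate of lactol 11 | CC(C)C[C@@H]1C2=C(OC(OC(C)=O)[C@H]1C(C)C)C(C)(C)C(=O)C(C)(C)C2=O
F5 | step 1 | racemic (E)-3-isopropyl-6-methylhept-3-en-2-ol | CC(O)/C(C(C)C)=C/CC(C)C
F6 | step 1 | (E)-3-isopropyl-6-methylhept-3-en-2-one | CC(=O)/C(C(C)C)=C/CC(C)C
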